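**Retrosynthetic overview**
1. The target is a symmetric 2,2'-bi(hydroxybenzoquinone); its two acidic OH groups are carried as methyl ethers (vinylogous esters) and released last by hydrolysis.
2. Key disconnection: the central quinone–quinone C–C bond, made by an intermolecular Michael addition of the monomer hydroquinone (carbon nucleophile) to the monomer methoxyquinone (acceptor), followed by re-oxidation of the biaryl tetrol.
3. The monomer quinone comes from para-oxidation of 3-methoxy-2-methyl-5-(2-phenylethyl)phenol, obtained by mono-demethylation of the symmetric dimethyl ether.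
4. The C-methyl group is installed by directed ortho-metalation between the two methoxy groups; the phenethyl arm comes from Horner–Wadsworth–Emmons olefination of 3,5-dimethoxybenzaldehyde and hydrogenation.
5. No ring is constructed: both six-membered rings are the purchased benzene ring of 3,5-dimethoxybenzaldehyde, converted to quinones by oxidation (steps 5 and 8).

Assumption: the SMILES carries no stereodescriptor, so the target is treated as having no stereocentre and no fixed axial configuration, and no enantioselective step is needed.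

**Route**

Step 1
Reactants: 1 3,5-dimethoxybenzaldehyde; 2 diethyl benzylphosphonate
Product: 4 (E)-1,3-dimethoxy-5-(2-phenylethenyl)benzene, via potassium phosphonate carbanion 3 (not isolated)
Conditions: 2, KOC(CH3)3 (1.2 equiv), THF, 0 °C, 30 min; then 1, 0 °C → rt
Reagents that add atoms: potassium tert-butoxide KOC(CH3)3, CC(C)(C)[O-].[K+] (supplies only the K+ of intermediate 3; product 4 takes no atoms from reagents)
Why: Horner–Wadsworth–Emmons olefination of a non-enolisable aryl aldehyde with the benzylic phosphonate carbanion gives the E-stilbene with a water-soluble phosphate by-product; no stereocentre forms and the alkene geometry is erased in step 2.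

Step 2
Reactants: 4 (E)-1,3-dimethoxy-5-(2-phenylethenyl)benzene
Product: 5 1,3-dimethoxy-5-(2-phenylethyl)benzene
Conditions: H2 (1 atm), 10% Pd/C, EtOAc, rt
Reagents that add atoms: none
Why: Heterogeneous catalytic hydrogenation saturates the stilbene C=C at 1 atm without touching the aryl methyl ethers or the aromatic rings.

Step 3
Reactants: 5 1,3-dimethoxy-5-(2-phenylethyl)benzene
Product: 7 1,3-dimethoxy-2-methyl-5-(2-phenylethyl)benzene, via aryllithium 6 (not isolated)
Conditions: n-C4H9Li (1.3 equiv), THF, 0 °C → rt, 2 h; then CH3I (1.5 equiv), 0 °C → rt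
Reagents that add atoms: iodomethane CH3I, CI (the new C-methyl group); n-butyllithium n-C4H9Li, [Li]CCCC (Li of intermediate 6 only)
Why: Directed ortho-metalation removes the ring proton flanked by both methoxy groups (the most acidic and best-coordinated site), and the aryllithium is trapped by SN2 methylation.

Step 4
Reactants: 7 1,3-dimethoxy-2-methyl-5-(2-phenylethyl)benzene
Product: 9 3-methoxy-2-methyl-5-(2-phenylethyl)phenol, via sodium phenoxide 8 (not isolated)
Conditions: NaSCH2CH3 (3 equiv), DMF, 140 °C, 3 h; then 1 M HCl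
Reagents that add atoms: sodium ethanethiolate NaSCH2CH3, CC[S-].[Na+] (Na+ of intermediate 8 only; product 9 takes no atoms from reagents)
Why: SN2 O-demethylation by thiolate stops after one methyl because the phenoxide formed will not release a second aryloxide, and the symmetric substrate can give only one mono-ether.

Step 5
Reactants: 9 3-methoxy-2-methyl-5-(2-phenylethyl)phenol
Product: 10 2-methoxy-3-methyl-6-(2-phenylethyl)cyclohexa-2,5-diene-1,4-dione
Conditions: (KSO3)2NO (2.5 equiv), aq. KH2PO4, acetone, 0 °C → rt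
Reagents that add atoms: potassium nitrosodisulfonate (KSO3)2NO, [O]N(S(=O)(=O)[O-])S(=O)(=O)[O-].[K+].[K+] (oxygen of the new C=O)
Why: Teuber oxidation: the nitrosodisulfonate radical converts a phenol with a free para position into the para-quinone, a conversion well established for 3-methoxy-5-alkylphenols.

Step 6
Reactants: 10 2-methoxy-3-methyl-6-(2-phenylethyl)cyclohexa-2,5-diene-1,4-dione (half of the material)
Product: 11 2-methoxy-3-methyl-6-(2-phenylethyl)benzene-1,4-diol
Conditions: Na2S2O4 (3 equiv), EtOAc/H2O, rt, Ar; used at once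
Reagents that add atoms: none
Why: Two-electron reduction of a quinone to its hydroquinone by dithionite is fast, essentially quantitative and touches no other group.

Step 7
Reactants: 10 2-methoxy-3-methyl-6-(2-phenylethyl)cyclohexa-2,5-diene-1,4-dione (1.0 equiv); 11 2-methoxy-3-methyl-6-(2-phenylethyl)benzene-1,4-diol (1.0 equiv)
Product: 13 4,4'-dimethoxy-3,3'-dimethyl-6,6'-bis(2-phenylethyl)biphenyl-2,2',5,5'-tetrol, via dienone Michael adduct 12 (not isolated)
Conditions: BF3·OEt2 (0.3 equiv), CH2Cl2, −20 °C → rt, Ar; aq. Na2S2O4 wash, crude carried on under Ar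
Reagents that add atoms: none
Why: Intermolecular Michael addition: the only free ring carbon of 11 (ortho to OH, para to OMe) attacks the only unsubstituted β-carbon of acid-activated 10 (β to the carbonyl that is not part of the vinylogous ester), and adduct 12 enolises to the biaryl, so the transient sp3 centre is lost and no stereocentre remains.

Step 8
Reactants: 13 4,4'-dimethoxy-3,3'-dimethyl-6,6'-bis(2-phenylethyl)biphenyl-2,2',5,5'-tetrol
Product: 14 5,5'-dimethoxy-6,6'-dimethyl-3,3'-bis(2-phenylethyl)-2,2'-bi(1,4-benzoquinone)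
Conditions: Ag2O (5 equiv), Na2SO4, THF, rt, dark
Reagents that add atoms: none
Why: Ag2O oxidises each hydroquinone ring to the quinone under neutral anhydrous conditions that leave the vinylogous methyl esters intact; unreacted monomer returns as separable 10.

Step 9
Reactants: 14 5,5'-dimethoxy-6,6'-dimethyl-3,3'-bis(2-phenylethyl)-2,2'-bi(1,4-benzoquinone)
Product: 16 5,5'-dihydroxy-6,6'-dimethyl-3,3'-bis(2-phenylethyl)-2,2'-bi(1,4-benzoquinone), via disodium bis-quinonolate 15 (not isolated)
Conditions: 1 M NaOH aq., MeOH/THF, rt, Ar; then 1 M HCl to pH 2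
Reagents that add atoms: sodium hydroxide NaOH, [Na+].[OH-] (oxygen of both new OH groups; Na+ of intermediate 15)
Why: Vinylogous ester saponification by addition–elimination: hydroxide adds to the methoxy-bearing β-carbon of each quinone enone, methoxide leaves, and the resulting vinylogous carboxylate is inert to further attack until acidified.

**Compound list**
1 | 3,5-dimethoxybenzaldehyde | COc1cc(C=O)cc(OC)c1 | starting material
2 | diethyl benzylphosphonate | CCOP(=O)(Cc1ccccc1)OCC | starting material
3 | potassium salt of the benzylic carbanion of diethyl benzylphosphonate | CCOP(=O)(OCC)[CH-]c1ccccc1.[K+] | intermediate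
4 | (E)-1,3-dimethoxy-5-(2-phenylethenyl)benzene ((E)-3,5-dimethoxystilbene) | COc1cc(/C=C/c2ccccc2)cc(OC)c1 | intermediate
5 | 1,3-dimethoxy-5-(2-phenylethyl)benzene | COc1cc(CCc2ccccc2)cc(OC)c1 | intermediate
6 | [2,6-dimethoxy-4-(2-phenylethyl)phenyl]lithium | [Li]c1c(OC)cc(CCc2ccccc2)cc1OC | intermediate
7 | 1,3-dimethoxy-2-methyl-5-(2-phenylethyl)benzene | COc1cc(CCc2ccccc2)cc(OC)c1C | intermediate
8 | sodium 3-methoxy-2-methyl-5-(2-phenylethyl)phenoxide | COc1cc(CCc2ccccc2)cc([O-])c1C.[Na+] | intermediate
9 | 3-methoxy-2-methyl-5-(2-phenylethyl)phenol | COc1cc(CCc2ccccc2)cc(O)c1C | intermediate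
10 | 2-methoxy-3-methyl-6-(2-phenylethyl)cyclohexa-2,5-diene-1,4-dione (monomer methoxyquinone) | COC1=C(C)C(=O)C=C(CCc2ccccc2)C1=O | intermediate
11 | 2-methoxy-3-methyl-6-(2-phenylethyl)benzene-1,4-diol (monomer hydroquinone) | COc1c(C)c(O)cc(CCc2ccccc2)c1O | intermediate
12 | 6-[2,5-dihydroxy-4-methoxy-3-methyl-6-(2-phenylethyl)phenyl]-4-hydroxy-3-methoxy-2-methyl-5-(2-phenylethyl)cyclohexa-2,4-dien-1-one (racemic, transient) | COC1=C(C)C(=O)C(c2c(O)c(C)c(OC)c(O)c2CCc2ccccc2)C(CCc2ccccc2)=C1O | intermediate
13 | 4,4'-dimethoxy-3,3'-dimethyl-6,6'-bis(2-phenylethyl)biphenyl-2,2',5,5'-tetrol | COc1c(C)c(O)c(-c2c(O)c(C)c(OC)c(O)c2CCc2ccccc2)c(CCc2ccccc2)c1O | intermediate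
14 | 5,5'-dimethoxy-6,6'-dimethyl-3,3'-bis(2-phenylethyl)-2,2'-bi(1,4-benzoquinone) | COC1=C(C)C(=O)C(=C(CCc2ccccc2)C1=O)C1=C(CCc2ccccc2)C(=O)C(OC)=C(C)C1=O | intermediate
15 | disodium salt of 16 (both hydroxyquinone OH groups deprotonated) | CC1=C([O-])C(=O)C(CCc2ccccc2)=C(C2=C(CCc3ccccc3)C(=O)C([O-])=C(C)C2=O)C1=O.[Na+].[Na+] | intermediate
16 | 5,5'-dihydroxy-6,6'-dimethyl-3,3'-bis(2-phenylethyl)-2,2'-bi(1,4-benzoquinone) (CNP0136737.0) | CC1=C(O)C(=O)C(CCc2ccccc2)=C(C2=C(CCc3ccccc3)C(=O)C(O)=C(C)C2=O)C1=O | target

**Totals**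
Total step count: 9. Longest linear sequence: 9 steps (1 → 4 → 5 → 7 → 9 → 10 → 11 → 13 → 14 → 16); compound 10 is used twice, as the acceptor and as the precursor of 11.

**Steps most likely to fail, with fallbacks**

Step 7 (Michael biaryl coupling) is the most exposed, because the new bond is flanked by four ortho substituents and quinone/hydroquinone redox exchange can slow the addition. The fallback sets out from compound 11 and comes back at compound 14. Hydroquinone 11 is O-methylated (CH3I, K2CO3, acetone, reflux, Ar) to 1,3,4-trimethoxy-2-methyl-5-(2-phenylethyl)benzene F1. This is iodinated at its single free ring position (N-iodosuccinimide, cat. CF3CO2H, MeCN, rt) to 1-iodo-2,4,5-trimethoxy-3-methyl-6-(2-phenylethyl)benzene F2. Ullmann homocoupling (activated Cu powder, DMF, 150 °C) gives 2,2',4,4',5,5'-hexamethoxy-3,3'-dimethyl-6,6'-bis(2-phenylethyl)biphenyl F3. Oxidative demethylation of F3 with (NH4)2Ce(NO3)6 in MeCN/H2O at 0 °C gives bis(methoxyquinone) 14.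

Step 5 (Teuber oxidation) can give low yields because the reagent is unstable and the phenol is lipophilic. The fallback sets out from compound 7 and comes back at compound 10, bypassing 8 and 9. Vilsmeier–Haack formylation of 7 (POCl3, DMF, 0 → 80 °C) gives 2,4-dimethoxy-3-methyl-6-(2-phenylethyl)benzaldehyde F4. Baeyer–Villiger (Dakin-type) oxidation with mCPBA in CH2Cl2 gives 2,4-dimethoxy-3-methyl-6-(2-phenylethyl)phenyl formate F5. Methanolysis (K2CO3, MeOH) gives 2,4-dimethoxy-3-methyl-6-(2-phenylethyl)phenol F6. Oxidation of this para-methoxyphenol with (NH4)2Ce(NO3)6 in MeCN/H2O at 0 °C gives quinone 10.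

Step 9 (double vinylogous ester hydrolysis) may be complicated by base sensitivity of the bis-quinone. The fallback sets out from compound 13 and comes back at compound 16. Tetrol 13 is demethylated at the arene stage (BBr3, CH2Cl2, −78 °C → rt, aqueous work-up under Ar) to 3,3'-dimethyl-6,6'-bis(2-phenylethyl)biphenyl-2,2',4,4',5,5'-hexol F7. Oxidation of F7 with Ag2O in THF (or simply air) converts each hydroxyhydroquinone ring directly into the hydroxyquinone of 16.

**Further compounds**
F1 | step 7 | 1,3,4-trimethoxy-2-methyl-5-(2-phenylethyl)benzene | COc1cc(CCc2ccccc2)c(OC)c(OC)c1C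
F2 | step 7 | 1-iodo-2,4,5-trimethoxy-3-methyl-6-(2-phenylethyl)benzene | COc1c(I)c(CCc2ccccc2)c(OC)c(OC)c1C
F3 | step 7 | 2,2',4,4',5,5'-hexamethoxy-3,3'-dimethyl-6,6'-bis(2-phenylethyl)biphenyl | COc1c(C)c(OC)c(OC)c(CCc2ccccc2)c1-c1c(OC)c(C)c(OC)c(OC)c1CCc1ccccc1
F4 | step 5 | 2,4-dimethoxy-3-methyl-6-(2-phenylethyl)benzaldehyde | COc1cc(CCc2ccccc2)c(C=O)c(OC)c1C
F5 | step 5 | 2,4-dimethoxy-3-methyl-6-(2-phenylethyl)phenyl formate | COc1cc(CCc2ccccc2)c(OC=O)c(OC)c1C
F6 | step 5 | 2,4-dimethoxy-3-methyl-6-(2-phenylethyl)phenol | COc1cc(CCc2ccccc2)c(O)c(OC)c1C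
F7 | step 9 | 3,3'-dimethyl-6,6'-bis(2-phenylethyl)biphenyl-2,2',4,4',5,5'-hexol | Cc1c(O)c(O)c(CCc2ccccc2)c(c1O)-c1c(O)c(C)c(O)c(O)c1CCc1ccccc1
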